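**Plan**

- The retrosynthesis first cuts C1–C8 of the cyclohexanone ring (C1, C8, C7, C6, C5, C9). C5 then carries two identical (R)-2-isopropenyl-5-methylhex-4-enyl (lavandulyl) arms: the ring chain C6–C7(prenyl)–C8Me2 is a cyclised lavandulyl group, and C7 has the same configuration and ligand ranking as the side-chain centre C2′. C5 is therefore not a stereocentre in the monocyclic precursor 17.
- The vinylogous acid 17 is cut at C3–C4 and C1–C9 into a 2,2-dialkylmalonyl dichloride (C4–C5–C9) and a β-methoxy enone (C1–C2–C3) that already carries prenyl, OMe and benzoyl. The malonyl unit is cut at both C5–CH2 bonds into dimethyl malonate and (S)-lavandulyl iodide.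
- Forward: an auxiliary-controlled deconjugative prenylation makes the one chiral building block, which is used twice. Malonate bis-alkylation builds C5, a [3+3] Claisen/Dieckmann annulation closes the ring C1–C2–C3–C4–C5–C9 with the OMe position fixed, and an acid-mediated cation–enol cyclisation closes C1–C8 to give the bicyclo[3.3.1]nonane.
- Stereochemistry: C7 and C2′ come from the auxiliary; any minor enantiomer of 7 should end up mainly in a separable heterochiral diastereomer of 10. C1 and C5 arise in the last step by desymmetrisation of the two arms through a chair with the C7 prenyl equatorial.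

Key step: step 11

Remark: atom numbers are those of the target core (C1 = bridgehead next to C8Me2, C5 = bridgehead with the side chain, C9 = bridging C=O) and are used for precursors too; the target is read as (1R,5R,7R,2′R) with the C7 prenyl exo (trans to the C2–C4 bridge), and 17 is drawn as one of its rapidly equilibrating enol tautomers.

**Step 1**
Reactants: 1 (S)-4-benzyloxazolidin-2-one; 2 3-methylbut-2-enoyl chloride
Product: 3 (S)-4-benzyl-3-(3-methylbut-2-enoyl)oxazolidin-2-one
Conditions: n-BuLi, THF, −78 °C; then 2, −78 → 0 °C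
Reagents that add atoms: none
Why: N-acylation of the lithiated oxazolidinone by the acid chloride attaches the chiral auxiliary and creates no stereocentre.

**Step 2**
Reactants: 3 (S)-4-benzyl-3-(3-methylbut-2-enoyl)oxazolidin-2-one; 4 prenyl bromide
Product: 5 (4S)-4-benzyl-3-[(2S)-5-methyl-2-(prop-1-en-2-yl)hex-4-enoyl]oxazolidin-2-one
Conditions: NaHMDS, THF, −78 °C; then 4, −78 → −40 °C
Reagents that add atoms: none
Why: Deconjugative α-alkylation of the chelated Z(O)-sodium dienolate (Evans-type auxiliary alkylation) should deliver the prenyl group anti to the benzyl group, which sets the (S) centre that later becomes both C7 and C2′, while the double bond moves out of conjugation to give the isopropenyl group.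

**Step 3**
Reactants: 5 alkylated imide
Product: 6 (S)-lavandulol [(2S)-5-methyl-2-(prop-1-en-2-yl)hex-4-en-1-ol]
Conditions: LiBH4, Et2O, H2O (1 equiv), 0 °C
Reagents that add atoms: none
Why: Reductive cleavage of the imide with lithium borohydride should release the primary alcohol without epimerising or conjugating the β,γ-unsaturated centre and returns the auxiliary.

**Step 4**
Reactants: 6 (S)-lavandulol
Product: 7 (S)-lavandulyl iodide [(2S)-1-iodo-5-methyl-2-(prop-1-en-2-yl)hex-4-ene]
Conditions: PPh3, I2, imidazole, CH2Cl2, 0 °C → rt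
Reagents that add atoms: iodine, II
Why: The Appel iodination converts the primary alcohol into the iodide under neutral conditions and breaks no bond at the stereocentre.

**Step 5**
Reactants: 8 dimethyl malonate; 7 (S)-lavandulyl iodide (2.2 equiv)
Product: 10 dimethyl 2,2-bis[(2R)-5-methyl-2-(prop-1-en-2-yl)hex-4-en-1-yl]malonate, via monoalkylated malonate 9 (not isolated)
Conditions: NaH (2.4 equiv), DMF, 0 °C; 7, 0 → 60 °C
Reagents that add atoms: none
Why: Two successive SN2 alkylations of the soft, weakly basic malonate anion (malonic ester synthesis) should give only C-alkylation and build the quaternary carbon that becomes C5 with two identical arms, so this carbon is not a stereocentre (the descriptor of the arms changes to R only through ligand ranking).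

**Step 6**
Reactants: 10 bis-alkylated malonate
Product: 11 2,2-bis[(2R)-5-methyl-2-(prop-1-en-2-yl)hex-4-en-1-yl]malonic acid
Conditions: KOH, EtOH/H2O, reflux; then 1 M HCl, 0 °C, to pH 2
Reagents that add atoms: potassium hydroxide, [K+].[OH-]
Why: Saponification under forcing basic conditions, to which the olefins are inert, followed by cold acidification should give the dialkylmalonic acid without decarboxylation.

**Step 7**
Reactants: 11 dialkylmalonic acid
Product: 12 2,2-bis[(2R)-5-methyl-2-(prop-1-en-2-yl)hex-4-en-1-yl]malonyl dichloride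
Conditions: 1-chloro-N,N,2-trimethylprop-1-en-1-amine (2.3 equiv), CH2Cl2, 0 °C → rt; used crude
Reagents that add atoms: 1-chloro-N,N,2-trimethylprop-1-en-1-amine (Ghosez reagent), CC(C)=C(Cl)N(C)C
Why: The α-chloro enamine converts both acids into acid chlorides under neutral conditions, without free HCl that could add to the isopropenyl and prenyl groups, and a disubstituted malonyl chloride cannot form a ketene.

**Step 8**
Reactants: 13 benzoylacetone; 4 prenyl bromide
Product: 14 7-methyl-1-phenyloct-6-ene-1,3-dione
Conditions: LDA (2.1 equiv), THF, 0 °C; then 4, −78 → 0 °C; aq. NH4Cl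
Reagents that add atoms: none
Why: γ-Alkylation of the β-diketone dianion takes place at the more basic terminal carbanion and places the future C1 prenyl chain regiospecifically.

**Step 9**
Reactants: 14 7-methyl-1-phenyloct-6-ene-1,3-dione
Product: 15 (E)-3-methoxy-7-methyl-1-phenylocta-2,6-dien-1-one
Conditions: HC(OMe)3, MeOH, TsOH (cat.), rt
Reagents that add atoms: trimethyl orthoformate, COC(OC)OC
Why: Acid-catalysed enol ether formation should occur at the more electrophilic alkyl ketone and leave the conjugated aryl ketone, which fixes the methoxy group on the carbon that becomes C2, between the future C1 and C3.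

**Step 10**
Reactants: 15 β-methoxy enone; 12 dialkylmalonyl dichloride
Product: 17 4-benzoyl-5-hydroxy-3-methoxy-2-(3-methylbut-2-en-1-yl)-6,6-bis[(2R)-5-methyl-2-(prop-1-en-2-yl)hex-4-en-1-yl]cyclohexa-2,4-dien-1-one, via open-chain keto acid chloride 16 (not isolated)
Conditions: 15, LDA (1.05 equiv), THF, −78 °C; added to 12, THF, −78 °C; then LiHMDS (2.2 equiv), −78 → 0 °C; aq. citric acid
Reagents that add atoms: none
Why: Claisen-type C-acylation of the lithium dienolate followed by Dieckmann-type closure onto the second acid chloride (an Effenberger-type [3+3] annulation) should form the C1–C9 and C3–C4 bonds, and since the malonyl unit is symmetric either order of acylation gives the same ring, closure through the C2 oxygen is blocked by the methyl ether, and the chelated vinylogous acid is the thermodynamic sink with no new stereocentre.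

**Step 11**
Reactants: 17 bis-lavandulyl vinylogous acid
Product: 18 (1R,5R,7R)-3-benzoyl-2-methoxy-8,8-dimethyl-1,7-bis(3-methylbut-2-en-1-yl)-5-[(2R)-5-methyl-2-(prop-1-en-2-yl)hex-4-en-1-yl]bicyclo[3.3.1]non-2-ene-4,9-dione
Conditions: HCO2H/CH2Cl2 (1:1), 0 → 23 °C, stopped at full conversion
Reagents that add atoms: none
Why: Formic acid should protonate the terminal carbon of one isopropenyl group while the enol carbon C1 attacks the developing tertiary cation C8, and loss of the enol proton leaves the C2 methyl enol ether and the C4 and C9 ketones of 18, so no separate methylation is needed. The closest known reaction type is the Brønsted-acid-mediated biomimetic cation–enol cyclisation (a Conia-ene-like Markovnikov hydroalkylation) of dearomatised prenylated acylphloroglucinols to bicyclo[3.3.1]nonane-2,4,9-triones. The one new ring, the cyclohexanone C1–C8–C7–C6–C5–C9, closes in a 6-(enolendo)-exo-trig mode across the existing six-membered ring and so completes the bicycle. C5 and C1 become stereogenic together, and their sense is set by the C7 centre of the arm that closes through a chair with the C7 prenyl equatorial (exo); the other, diastereotopic arm would have to place its prenyl axial over the dienone or use a boat, and because both arms ionise reversibly the choice is made under Curtin–Hammett control. The step needs C1 rather than C3 or oxygen as nucleophile (C3 is deactivated and shielded by the chelated benzoyl group, and tertiary enol ethers formed at oxygen re-ionise in acid) and one of five olefins as electrophile (only an isopropenyl group can be protonated with assistance from the enol in a six-membered array). Once C1 is quaternary no enol nucleophile remains, so the second isopropenyl group, which is the C5 side chain of the target, should survive.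

**Compound list**

1 | (S)-4-benzyloxazolidin-2-one | O=C1OC[C@H](Cc2ccccc2)N1 | starting material
2 | 3-methylbut-2-enoyl chloride | CC(C)=CC(=O)Cl | starting material
3 | (S)-4-benzyl-3-(3-methylbut-2-enoyl)oxazolidin-2-one | CC(C)=CC(=O)N1[C@@H](Cc2ccccc2)COC1=O | intermediate
4 | prenyl bromide (1-bromo-3-methylbut-2-ene) | CC(C)=CCBr | starting material
5 | (4S)-4-benzyl-3-[(2S)-5-methyl-2-(prop-1-en-2-yl)hex-4-enoyl]oxazolidin-2-one | O=C1OC[C@H](Cc2ccccc2)N1C(=O)[C@H](C(C)=C)CC=C(C)C | intermediate
6 | (S)-lavandulol, (2S)-5-methyl-2-(prop-1-en-2-yl)hex-4-en-1-ol | OC[C@H](C(C)=C)CC=C(C)C | intermediate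
7 | (S)-lavandulyl iodide, (2S)-1-iodo-5-methyl-2-(prop-1-en-2-yl)hex-4-ene | IC[C@H](C(C)=C)CC=C(C)C | intermediate
8 | dimethyl malonate | COC(=O)CC(=O)OC | starting material
9 | dimethyl 2-[(2R)-5-methyl-2-(prop-1-en-2-yl)hex-4-en-1-yl]malonate | COC(=O)C(C[C@H](C(C)=C)CC=C(C)C)C(=O)OC | intermediate
10 | dimethyl 2,2-bis[(2R)-5-methyl-2-(prop-1-en-2-yl)hex-4-en-1-yl]malonate | COC(=O)C(C[C@H](C(C)=C)CC=C(C)C)(C[C@H](C(C)=C)CC=C(C)C)C(=O)OC | intermediate
11 | 2,2-bis[(2R)-5-methyl-2-(prop-1-en-2-yl)hex-4-en-1-yl]malonic acid | OC(=O)C(C[C@H](C(C)=C)CC=C(C)C)(C[C@H](C(C)=C)CC=C(C)C)C(=O)O | intermediate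
12 | 2,2-bis[(2R)-5-methyl-2-(prop-1-en-2-yl)hex-4-en-1-yl]malonyl dichloride | O=C(Cl)C(C[C@H](C(C)=C)CC=C(C)C)(C[C@H](C(C)=C)CC=C(C)C)C(=O)Cl | intermediate
13 | benzoylacetone (1-phenylbutane-1,3-dione) | CC(=O)CC(=O)c1ccccc1 | starting material
14 | 7-methyl-1-phenyloct-6-ene-1,3-dione | CC(C)=CCCC(=O)CC(=O)c1ccccc1 | intermediate
15 | (E)-3-methoxy-7-methyl-1-phenylocta-2,6-dien-1-one | CO/C(CCC=C(C)C)=C/C(=O)c1ccccc1 | intermediate
16 | (E)-5-methoxy-4-(3-methylbut-2-en-1-yl)-2,2-bis[(2R)-5-methyl-2-(prop-1-en-2-yl)hex-4-en-1-yl]-3,7-dioxo-7-phenylhept-5-enoyl chloride (epimers at the enolisable C4) | O=C(Cl)C(C[C@H](C(C)=C)CC=C(C)C)(C[C@H](C(C)=C)CC=C(C)C)C(=O)C(CC=C(C)C)/C(OC)=C\C(=O)c1ccccc1 | intermediate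
17 | 4-benzoyl-5-hydroxy-3-methoxy-2-(3-methylbut-2-en-1-yl)-6,6-bis[(2R)-5-methyl-2-(prop-1-en-2-yl)hex-4-en-1-yl]cyclohexa-2,4-dien-1-one | O=C1C(CC=C(C)C)=C(OC)C(C(=O)c2ccccc2)=C(O)C1(C[C@H](C(C)=C)CC=C(C)C)C[C@H](C(C)=C)CC=C(C)C | intermediate
18 | (1R,5R,7R)-3-benzoyl-2-methoxy-8,8-dimethyl-1,7-bis(3-methylbut-2-en-1-yl)-5-[(2R)-5-methyl-2-(prop-1-en-2-yl)hex-4-en-1-yl]bicyclo[3.3.1]non-2-ene-4,9-dione | C=C(C)[C@H](CC=C(C)C)C[C@@]12C[C@@H](CC=C(C)C)C(C)(C)[C@@](CC=C(C)C)(C1=O)C(OC)=C(C(=O)c1ccccc1)C2=O | target

**Step count and risks**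

Total step count: 11. Longest linear sequence: 9 (steps 1–7, 10, 11).

Steps most likely to fail:

1. Step 11. Protonation may not discriminate between the olefins: the prenyl groups may be attacked, the second isopropenyl group may isomerise to the tetrasubstituted olefin or close onto the C4 oxygen with loss of the methyl ether, and closure through a boat would give the C7-epimeric series. Fallback, from 17 back to 18: the C8 cation is generated without acid by metal-hydride hydrogen-atom transfer with radical–polar crossover (cobalt–salen catalyst, one equivalent of an N-fluoropyridinium oxidant, a silane). These conditions engage only 1,1-disubstituted olefins and are limited by the oxidant to one olefin per molecule; the cation equivalent is then trapped by C1 through the same chair. This fallback makes no new isolated compound (F0).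

2. Step 10. The dienolate may be acylated at oxygen, two dienolates may add to one dichloride to give oligomers, and attack on the neopentyl-type acid chloride may be slow. Fallback, from 10 and 15 back to 17: the annulation is split into an ester-based Claisen/Dieckmann sequence. One ester of 10 is saponified (KOH, 1 equiv, MeOH) to the half ester 3-methoxy-3-oxo-2,2-bis[(2R)-5-methyl-2-(prop-1-en-2-yl)hex-4-en-1-yl]propanoic acid F1. The Ghosez reagent converts it into methyl 3-chloro-3-oxo-2,2-bis[(2R)-5-methyl-2-(prop-1-en-2-yl)hex-4-en-1-yl]propanoate F2. The lithium dienolate of 15 is acylated with F2 to the isolable open-chain keto ester, methyl (E)-5-methoxy-4-(3-methylbut-2-en-1-yl)-2,2-bis[(2R)-5-methyl-2-(prop-1-en-2-yl)hex-4-en-1-yl]-3,7-dioxo-7-phenylhept-5-enoate F3. KOt-Bu in THF then closes F3 to 17 under thermodynamic control, so any O-acylated material is funnelled to the stabilised enolate.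

3. Step 5. The second alkylation at the tertiary malonate carbon may be slow, and the β-branched iodide may be lost by E2 elimination to a diene. Fallback, from 7 back to 11: malononitrile, a smaller and less basic carbanion, is bis-alkylated with 7 (NaH, DMF) to 2,2-bis[(2R)-5-methyl-2-(prop-1-en-2-yl)hex-4-en-1-yl]propanedinitrile F4. DIBAL-H (toluene, −78 °C, then mild aqueous hydrolysis) reduces it to 2,2-bis[(2R)-5-methyl-2-(prop-1-en-2-yl)hex-4-en-1-yl]propanedial F5. Pinnick oxidation (NaClO2, NaH2PO4, 2-methylbut-2-ene, t-BuOH/H2O) gives the diacid 11.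

**Further compounds**

F0 | step 11 | none | none
F1 | step 10 | 3-methoxy-3-oxo-2,2-bis[(2R)-5-methyl-2-(prop-1-en-2-yl)hex-4-en-1-yl]propanoic acid | COC(=O)C(C[C@H](C(C)=C)CC=C(C)C)(C[C@H](C(C)=C)CC=C(C)C)C(=O)O
F2 | step 10 | methyl 3-chloro-3-oxo-2,2-bis[(2R)-5-methyl-2-(prop-1-en-2-yl)hex-4-en-1-yl]propanoate | COC(=O)C(C[C@H](C(C)=C)CC=C(C)C)(C[C@H](C(C)=C)CC=C(C)C)C(=O)Cl
F3 | step 10 | methyl (E)-5-methoxy-4-(3-methylbut-2-en-1-yl)-2,2-bis[(2R)-5-methyl-2-(prop-1-en-2-yl)hex-4-en-1-yl]-3,7-dioxo-7-phenylhept-5-enoate (epimers at the enolisable C4) | COC(=O)C(C[C@H](C(C)=C)CC=C(C)C)(C[C@H](C(C)=C)CC=C(C)C)C(=O)C(CC=C(C)C)/C(OC)=C\C(=O)c1ccccc1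
F4 | step 5 | 2,2-bis[(2R)-5-methyl-2-(prop-1-en-2-yl)hex-4-en-1-yl]propanedinitrile | N#CC(C[C@H](C(C)=C)CC=C(C)C)(C[C@H](C(C)=C)CC=C(C)C)C#N
F5 | step 5 | 2,2-bis[(2R)-5-methyl-2-(prop-1-en-2-yl)hex-4-en-1-yl]propanedial | O=CC(C[C@H](C(C)=C)CC=C(C)C)(C[C@H](C(C)=C)CC=C(C)C)C=O
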